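The C8–C10/C1–C3 chain comes from geraniol, sulfur is stitched in between C4 and C5 to give an eleven-membered thiacycle, and loss of SO2 contracts it to the ten-membered ring. Nothing was run, so every outcome below is a prediction.

**Plan**

Locants are germacrane-type: ring C1–C10 (C4=C5, C6–O lactone, C8–O ester, C10 carbinol), C11–C13 the methylene-lactone carbons, C14 = 10-Me, C15 = 4-Me; "thiacycle" means the ring S–C4–C3–C2–C1–C10–C9–C8–C7–C6–C5.
Retrosynthetic cuts, in order: lactone O6–C12 (oxidative lactonisation); ring C4=C5, opened to a C4–SO2–C5 bridge (Ramberg–Bäcklund); C4–C15; both C–S bonds; C3–C4 and C5–C6 (two chloromethyl ketones); C7–C8 (aldol).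
Forward: geraniol → C10 carbinol → lactone aldehyde → aldol → bis(chloromethyl ketone) → eleven-membered thiacycle → sulfone → ten-membered carbocycle by loss of SO2 → γ-lactone closed last.
Stereochemistry: C10 by catalytic Sharpless epoxidation; C7/C8 by the oxazolidinone auxiliary; C6 relayed from C8 by a 1,3-anti hydride shift that also places the tiglate on O8; C3 by catalyst-controlled transfer hydrogenation; 4Z from the cis-fused episulfone.
Enabling feature: the ring alkene C4=C5 lies between two oxygenated ring carbons (C3, C6); held as ketones they make C4 and C5 α-halo-ketone carbons for S-alkylation and C4 the only site for C-methylation, so one sulfur atom can be inserted between C4 and C5 and deleted again.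

Key step: step 17

Remark (assumptions): the hydroxy ketones 14–20 may sit partly as cyclic hemiketals with the C10 hydroxyl and are drawn, and taken to react, in the open form; transient or labile centres (lactol carbons of 9 and 28, C4 of 20, C5 of 23, C4/C5 of 24) are left unassigned, and C4 of 21–22 is drawn as the anti epimer, which is immaterial because C4 becomes sp2 in step 17.

**Route**

Step 1
Reactants: 1 3-methylbut-2-enoyl chloride; 2 (S)-4-benzyl-1,3-oxazolidin-2-one
Product: 3 (S)-4-benzyl-3-(3-methylbut-2-enoyl)-1,3-oxazolidin-2-one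
Conditions: 2, n-BuLi, THF, −78 °C; then 1, −78 → 0 °C
Reagents that add atoms: none
Why: N-acylation of the lithiated oxazolidinone by the acid chloride (attachment of the Evans auxiliary), with no new stereocentre.

Step 2
Reactants: 3 (S)-4-benzyl-3-(3-methylbut-2-enoyl)-1,3-oxazolidin-2-one
Product: 4 (S)-4-benzyl-3-[(E)-4-hydroxy-3-methylbut-2-enoyl]-1,3-oxazolidin-2-one
Conditions: SeO2 (0.5 equiv), t-BuOOH, CH2Cl2, 40 °C
Reagents that add atoms: tert-butyl hydroperoxide, CC(C)(C)OO
Why: SeO2 allylic oxidation (ene reaction, then [2,3]-shift) of a β,β-dimethyl enoyl unit should hydroxylate the methyl trans to the carbonyl, as with senecioate esters, leaving the cis methyl for the later γ-deprotonation.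

Step 3
Reactants: 4 (S)-4-benzyl-3-[(E)-4-hydroxy-3-methylbut-2-enoyl]-1,3-oxazolidin-2-one
Product: 5 (S)-4-benzyl-3-[(E)-4-(tert-butyldimethylsilyloxy)-3-methylbut-2-enoyl]-1,3-oxazolidin-2-one
Conditions: TBSCl, imidazole, CH2Cl2, 0 °C → rt
Reagents that add atoms: tert-butyldimethylsilyl chloride, CC(C)(C)[Si](C)(C)Cl
Why: Silylation of the primary allylic alcohol masks the future C12 oxygen through the basic and organometallic steps.

Step 4
Reactants: 6 geraniol
Product: 7 (2S,3S)-2,3-epoxygeraniol, [(2S,3S)-3-methyl-3-(4-methylpent-3-en-1-yl)oxiran-2-yl]methanol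
Conditions: Ti(OiPr)4 (5 mol%), L-(+)-diethyl tartrate (6 mol%), t-BuOOH, 4 Å MS, CH2Cl2, −20 °C
Reagents that add atoms: tert-butyl hydroperoxide, CC(C)(C)OO
Why: Sharpless asymmetric epoxidation of the allylic alcohol, in which the L-(+)-tartrate catalyst delivers oxygen to the face that gives the (2S,3S)-epoxide and so fixes the later C10 centre.

Step 5
Reactants: 7 (2S,3S)-2,3-epoxygeraniol
Product: 8 (S)-3,7-dimethyloct-6-ene-1,3-diol
Conditions: Red-Al, THF, 0 °C → rt
Reagents that add atoms: none
Why: Hydride is delivered intramolecularly from the alkoxyaluminate to C2 of the 2,3-epoxy alcohol (regioselective reductive opening to the 1,3-diol), and the tertiary C–O bond is untouched, so the configuration is retained.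

Step 6
Reactants: 8 (S)-3,7-dimethyloct-6-ene-1,3-diol
Product: 10 2-[(2S)-2-methyl-5-oxooxolan-2-yl]acetaldehyde, via lactol 9 (not isolated)
Conditions: O3, CH2Cl2/MeOH, −78 °C; Me2S; then TEMPO (10 mol%), PhI(OAc)2, CH2Cl2, rt
Reagents that add atoms: ozone, [O-][O+]=O
Why: Ozonolysis of the trisubstituted alkene gives the C3 aldehyde, which closes on the tertiary hydroxyl to lactol 9, and TEMPO/PhI(OAc)2 oxidises the lactol to the γ-lactone and the primary alcohol to the C8 aldehyde, so the lactone both masks O10 and activates C3.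

Step 7
Reactants: 5 (S)-4-benzyl-3-[(E)-4-(tert-butyldimethylsilyloxy)-3-methylbut-2-enoyl]-1,3-oxazolidin-2-one; 10 2-[(2S)-2-methyl-5-oxooxolan-2-yl]acetaldehyde
Product: 12 (S)-4-benzyl-3-[(2S,3R)-3-hydroxy-4-[(2S)-2-methyl-5-oxooxolan-2-yl]-2-[3-(tert-butyldimethylsilyloxy)prop-1-en-2-yl]butanoyl]-1,3-oxazolidin-2-one, via boron dienolate 11 (not isolated)
Conditions: 5, n-Bu2BOTf, Et3N, CH2Cl2, −78 → 0 °C; then 10, −78 → −10 °C; pH 7 buffer, MeOH, H2O2, 0 °C
Reagents that add atoms: none
Why: Evans boron aldol of an enoyl imide by γ-deprotonation to the Z(O)-dienolate, which reacts at its α-carbon through a chair (Zimmerman–Traxler) transition state on the face away from the benzyl group, so that C7 (S) and C8 (R) arise syn under auxiliary control.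

Step 8
Reactants: 12 aldol adduct
Product: 13 (2S,3R)-3-hydroxy-N-methoxy-N-methyl-4-[(2S)-2-methyl-5-oxooxolan-2-yl]-2-[3-(tert-butyldimethylsilyloxy)prop-1-en-2-yl]butanamide
Conditions: MeNH(OMe)·HCl, AlMe3, CH2Cl2, −20 → 0 °C
Reagents that add atoms: N,O-dimethylhydroxylamine hydrochloride, CNOC.Cl
Why: Aluminium-amide transamination to the Weinreb amide is fast at the chelating β-hydroxy imide and should leave the unactivated γ-lactone for the next step, and it releases the auxiliary without touching C7.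

Step 9
Reactants: 13 Weinreb amide lactone
Product: 14 (3S,4R,6S)-1,10-dichloro-4,6-dihydroxy-6-methyl-3-[3-(tert-butyldimethylsilyloxy)prop-1-en-2-yl]decane-2,9-dione (ClCH2–C6(=O) and ClCH2–C3(=O) ketones)
Conditions: ICH2Cl, MeLi·LiBr, THF, −78 °C; AcOH, −78 °C
Reagents that add atoms: chloroiodomethane, ClCI
Why: Chloromethyllithium adds once to each acyl group (chloromethyl ketone synthesis from Weinreb amides and from esters or lactones), because the chelated amide adduct and the lithium lactolate are stable at −78 °C and collapse only on the acidic quench, which supplies C5 and C4 together.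

Step 10
Reactants: 14 bis(chloromethyl ketone)
Product: 16 (6S,8R,9S)-6,8-dihydroxy-6-methyl-9-[3-(tert-butyldimethylsilyloxy)prop-1-en-2-yl]-1-thiacycloundecane-3,10-dione (thiacycle, 3,6-dioxo in germacrane locants), via mercapto ketone 15 (not isolated)
Conditions: NaSH, NaHCO3, THF/MeOH, slow addition of 14, 2 mM, 0 °C → rt
Reagents that add atoms: sodium hydrosulfide, [Na+].[SH-]
Why: Twofold S-alkylation of hydrosulfide by the two α-chloro ketones (cyclic sulfide synthesis from a bis-electrophile) closes the eleven-membered ring at high dilution, the α-halo ketones being the fastest SN2 partners for thiolate and the near-neutral medium sparing the β-hydroxy, β,γ-unsaturated C6 ketone.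

Step 11
Reactants: 16 thiacycle diketone diol
Product: 17 thiacycle 3-ketone with 6-hydroxy (6,8-anti), 8-O-[(E)-2-methylbut-2-enoyl], 10-hydroxy and 12-O-TBS; C6, C7, C8, C10 arranged as in the target
Conditions: (E)-2-methylbut-2-enal (excess), SmI2 (30 mol%, premixed with the aldehyde), THF, −10 °C
Reagents that add atoms: (E)-2-methylbut-2-enal, C/C=C(\C)C=O
Why: Evans–Tishchenko reduction, in which the samarium(III)-bound hemiacetal of the C8 hydroxyl transfers hydride to the C6 ketone through a chair transition state, sets C6 1,3-anti to C8 and leaves O8 as the tiglate in the same event, and only the ketone with a β-hydroxyl (C6, not C3) can react.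

Step 12
Reactants: 17 6-hydroxy 8-tiglate
Product: 18 6-O-tert-butyldimethylsilyl ether of 17
Conditions: TBSCl, imidazole, DMAP (cat.), DMF, 35 °C
Reagents that add atoms: tert-butyldimethylsilyl chloride, CC(C)(C)[Si](C)(C)Cl
Why: Silylation of the only secondary hydroxyl blocks 1,3-acyl migration of the tiglate and β-alkoxide chemistry in the later basic steps, the tertiary C10 hydroxyl being inert to these non-enolising conditions.

Step 13
Reactants: 18 keto sulfide
Product: 19 thiacycle S,S-dioxide (β-keto sulfone) of 18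
Conditions: (NH4)6Mo7O24·4H2O (cat.), 30% H2O2, EtOH, 0 °C → rt
Reagents that add atoms: hydrogen peroxide, OO
Why: Molybdate-catalysed peroxide oxidation takes the sulfide to the sulfone chemoselectively over the 1,1-disubstituted alkene and the electron-poor tiglate.

Step 14
Reactants: 19 β-keto sulfone
Product: 20 4-methyl β-keto sulfone (C15 installed; C4 epimers interconvert)
Conditions: MeI, K2CO3, acetone, rt
Reagents that add atoms: iodomethane, CI
Why: C-Alkylation of the β-keto sulfone occurs only at C4, the one carbon flanked by both C=O and SO2, since C5 is activated by the sulfone alone and is not deprotonated by carbonate.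

Step 15
Reactants: 20 4-methyl β-keto sulfone
Product: 21 (3S)-3-hydroxy-4-methyl sulfone (C4 drawn anti)
Conditions: RuCl(p-cymene)(TsDPEN) (3 mol%, enantiomer as required for 21), HCO2H/Et3N (5:2), DMF, 35 °C
Reagents that add atoms: none
Why: Noyori–Ikariya asymmetric transfer hydrogenation of a β-keto sulfone with dynamic kinetic resolution at the acidic C4 should give the (3S) carbinol under catalyst control, with the sulfonyl-bearing carbon in the position an aryl group takes in the usual model.

Step 16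
Reactants: 21 (3S)-β-hydroxy sulfone
Product: 22 3-O-tert-butyldimethylsilyl ether of 21
Conditions: TBSOTf, 2,6-lutidine, CH2Cl2, −78 → 0 °C
Reagents that add atoms: tert-butyldimethylsilyl triflate, CC(C)(C)[Si](C)(C)OS(=O)(=O)C(F)(F)F
Why: Silylation of the secondary C3 hydroxyl prevents retro-addition of the β-hydroxy sulfone and O–H insertion of difluorocarbene in the next step.

Step 17
Reactants: 22 eleven-membered sulfone
Product: 25 (4Z)-ten-membered carbocycle with 3,6,12-tris-O-TBS, 8-O-tigloyl and 10-hydroxy, via α-bromo sulfone 23 (not isolated), via episulfone 24 (not isolated)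
Conditions: CBr2F2, KOH/Al2O3, t-BuOH/CH2Cl2, 0 °C → rt
Reagents that add atoms: none
Why: Hydroxide on alumina deprotonates α to the sulfonyl group and CBr2F2 transfers Br+ to that carbanion (C5); a second deprotonation at C4 displaces bromide in a 1,3-elimination to episulfone 24, which loses SO2 in a stereospecific cheletropic step, so the eleven-membered thiacycle contracts to the ten-membered carbocycle with C4=C5 in place. The closest known reaction type is the Ramberg–Bäcklund ring contraction of medium-ring and macrocyclic sulfones, including one-pot halogenative variants and trisubstituted ring alkenes. Two rings close: the thiirane dioxide by 3-exo-tet attack of the C4 carbanion on C5–Br, and the carbocycle by that same C4–C5 bond across the thiacycle (contraction by one atom). No sp3 stereocentre is created; the alkene geometry is set by the cis-fused episulfone, which is kinetically favoured under hydroxide conditions and less strained on a ten-membered ring, so the 4Z alkene should result. The step needs halogenation and 1,3-elimination to outrun β-elimination of the C3 and C6 silyloxy groups and hydroxide attack on the tiglate; silyl ethers are poor leaving groups, bromine transfer is fast, and the heterogeneous base is poorly nucleophilic toward a hindered conjugated ester.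

Step 18
Reactants: 25 tris-silyl ether
Product: 26 (4Z)-ten-membered 3,6,10,12-tetrahydroxy 8-tiglate
Conditions: HF·pyridine, pyridine, THF, 0 °C → rt
Reagents that add atoms: none
Why: Fluoride-mediated cleavage removes the three silyl ethers under buffered acidic conditions that cannot trigger base-induced acyl migration of the tiglate.

Step 19
Reactants: 26 tetrahydroxy tiglate
Product: 29 target CNP0137971.1, via hydroxy enal 27 (not isolated), via lactol 28 (not isolated)
Conditions: TEMPO (20 mol%), PhI(OAc)2, CH2Cl2, rt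
Reagents that add atoms: none
Why: TEMPO/PhI(OAc)2 oxidative lactonisation oxidises the primary allylic C12 alcohol faster than the secondary ones, the cis C6 hydroxyl traps the enal as lactol 28, and a second oxidation gives the cis-fused α-methylene-γ-lactone while O8 is blocked as the tiglate.

**Compound list**

1 | 3-methylbut-2-enoyl chloride | CC(C)=CC(=O)Cl | starting material
2 | (S)-4-benzyl-1,3-oxazolidin-2-one | O=C1OC[C@H](Cc2ccccc2)N1 | starting material
3 | (S)-4-benzyl-3-(3-methylbut-2-enoyl)-1,3-oxazolidin-2-one | CC(C)=CC(=O)N1[C@@H](Cc2ccccc2)COC1=O | intermediate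
4 | (S)-4-benzyl-3-[(E)-4-hydroxy-3-methylbut-2-enoyl]-1,3-oxazolidin-2-one | OC/C(C)=C/C(=O)N1[C@@H](Cc2ccccc2)COC1=O | intermediate
5 | (S)-4-benzyl-3-[(E)-4-(tert-butyldimethylsilyloxy)-3-methylbut-2-enoyl]-1,3-oxazolidin-2-one | CC(C)(C)[Si](C)(C)OC/C(C)=C/C(=O)N1[C@@H](Cc2ccccc2)COC1=O | intermediate
6 | geraniol, (E)-3,7-dimethylocta-2,6-dien-1-ol | CC(C)=CCC/C(C)=C/CO | starting material
7 | (2S,3S)-2,3-epoxygeraniol | OC[C@@H]1O[C@@]1(C)CCC=C(C)C | intermediate
8 | (S)-3,7-dimethyloct-6-ene-1,3-diol | OCC[C@@](C)(O)CCC=C(C)C | intermediate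
9 | (5S)-5-(2-hydroxyethyl)-5-methyloxolan-2-ol, lactol, both anomers | OCC[C@]1(C)CCC(O)O1 | intermediate
10 | 2-[(2S)-2-methyl-5-oxooxolan-2-yl]acetaldehyde | O=CC[C@]1(C)CCC(=O)O1 | intermediate
11 | Z(O) di-n-butylboron dienolate of 5 | CCCCB(CCCC)O/C(=C\C(=C)CO[Si](C)(C)C(C)(C)C)N1[C@@H](Cc2ccccc2)COC1=O | intermediate
12 | syn-aldol adduct, (7S,8R,10S) in germacrane locants, imide at C6, lactone at C3/O10 | O=C1CC[C@](C)(O1)C[C@@H](O)[C@H](C(=C)CO[Si](C)(C)C(C)(C)C)C(=O)N1[C@@H](Cc2ccccc2)COC1=O | intermediate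
13 | Weinreb amide of 12 (C6), lactone retained | O=C1CC[C@](C)(O1)C[C@@H](O)[C@H](C(=C)CO[Si](C)(C)C(C)(C)C)C(=O)N(C)OC | intermediate
14 | (3S,4R,6S)-1,10-dichloro-4,6-dihydroxy-6-methyl-3-[3-(tert-butyldimethylsilyloxy)prop-1-en-2-yl]decane-2,9-dione | ClCC(=O)CC[C@](C)(O)C[C@@H](O)[C@H](C(=C)CO[Si](C)(C)C(C)(C)C)C(=O)CCl | intermediate
15 | mercapto ketone, 14 with SH in place of the C4 chlorine | SCC(=O)CC[C@](C)(O)C[C@@H](O)[C@H](C(=C)CO[Si](C)(C)C(C)(C)C)C(=O)CCl | intermediate
16 | (6S,8R,9S)-6,8-dihydroxy-6-methyl-9-[3-(tert-butyldimethylsilyloxy)prop-1-en-2-yl]-1-thiacycloundecane-3,10-dione | O=C1CSCC(=O)CC[C@](C)(O)C[C@@H](O)[C@@H]1C(=C)CO[Si](C)(C)C(C)(C)C | intermediate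
17 | thiacycle: 3-oxo, 6-hydroxy (anti to O8), 8-O-tigloyl, 10-hydroxy, 12-O-TBS | O[C@@H]1CSCC(=O)CC[C@](C)(O)C[C@@H](OC(=O)/C(C)=C/C)[C@@H]1C(=C)CO[Si](C)(C)C(C)(C)C | intermediate
18 | 6-O-TBS ether of 17 | CC(C)(C)[Si](C)(C)O[C@@H]1CSCC(=O)CC[C@](C)(O)C[C@@H](OC(=O)/C(C)=C/C)[C@@H]1C(=C)CO[Si](C)(C)C(C)(C)C | intermediate
19 | S,S-dioxide of 18 (β-keto sulfone) | CC(C)(C)[Si](C)(C)O[C@@H]1CS(=O)(=O)CC(=O)CC[C@](C)(O)C[C@@H](OC(=O)/C(C)=C/C)[C@@H]1C(=C)CO[Si](C)(C)C(C)(C)C | intermediate
20 | 4-methyl derivative of 19, C4 epimers interconverting | CC(C)(C)[Si](C)(C)O[C@@H]1CS(=O)(=O)C(C)C(=O)CC[C@](C)(O)C[C@@H](OC(=O)/C(C)=C/C)[C@@H]1C(=C)CO[Si](C)(C)C(C)(C)C | intermediate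
21 | (3S)-3-hydroxy-4-methyl sulfone, C4 drawn anti | CC(C)(C)[Si](C)(C)O[C@@H]1CS(=O)(=O)[C@@H](C)[C@@H](O)CC[C@](C)(O)C[C@@H](OC(=O)/C(C)=C/C)[C@@H]1C(=C)CO[Si](C)(C)C(C)(C)C | intermediate
22 | 3-O-TBS ether of 21 | CC(C)(C)[Si](C)(C)O[C@@H]1CS(=O)(=O)[C@@H](C)[C@@H](O[Si](C)(C)C(C)(C)C)CC[C@](C)(O)C[C@@H](OC(=O)/C(C)=C/C)[C@@H]1C(=C)CO[Si](C)(C)C(C)(C)C | intermediate
23 | 5-bromo derivative of 22, C5 epimers | CC(C)(C)[Si](C)(C)O[C@@H]1C(Br)S(=O)(=O)[C@@H](C)[C@@H](O[Si](C)(C)C(C)(C)C)CC[C@](C)(O)C[C@@H](OC(=O)/C(C)=C/C)[C@@H]1C(=C)CO[Si](C)(C)C(C)(C)C | intermediate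
24 | cis-fused 4,5-episulfone (thiirane 1,1-dioxide on the ten-membered ring) | CC(C)(C)[Si](C)(C)O[C@@H]1C2C(C)(S2(=O)=O)[C@@H](O[Si](C)(C)C(C)(C)C)CC[C@](C)(O)C[C@@H](OC(=O)/C(C)=C/C)[C@@H]1C(=C)CO[Si](C)(C)C(C)(C)C | intermediate
25 | (4Z)-ten-membered carbocycle: 3,6,12-tris-O-TBS, 8-O-tigloyl, 10-hydroxy | CC(C)(C)[Si](C)(C)O[C@@H]1/C=C(/C)[C@@H](O[Si](C)(C)C(C)(C)C)CC[C@](C)(O)C[C@@H](OC(=O)/C(C)=C/C)[C@@H]1C(=C)CO[Si](C)(C)C(C)(C)C | intermediate
26 | (4Z)-3,6,10,12-tetrahydroxy 8-tiglate | O[C@@H]1/C=C(/C)[C@@H](O)CC[C@](C)(O)C[C@@H](OC(=O)/C(C)=C/C)[C@@H]1C(=C)CO | intermediate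
27 | 12-aldehyde (hydroxy enal) of 26 | O[C@@H]1/C=C(/C)[C@@H](O)CC[C@](C)(O)C[C@@H](OC(=O)/C(C)=C/C)[C@@H]1C(=C)C=O | intermediate
28 | 6,12-lactol, both anomers | C=C1C(O)O[C@@H]2/C=C(/C)[C@@H](O)CC[C@](C)(O)C[C@@H](OC(=O)/C(C)=C/C)[C@H]12 | intermediate
29 | CNP0137971.1, (3S,4Z,6R,7S,8R,10S)-3,10-dihydroxy-8-tigloyloxy-germacra-4,11(13)-dien-12,6-olide | C=C1C(=O)O[C@@H]2/C=C(/C)[C@@H](O)CC[C@](C)(O)C[C@@H](OC(=O)/C(C)=C/C)[C@H]12 | target

**Step count and risks**

Total step count: 19. Longest linear sequence: 16 steps (6 → 29, steps 4–19; the branch from 1 and 2, steps 1–3 then 7–19, is equally long).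

Step 17 (ring contraction). The process at risk is attack of hydroxide on the C8 tiglate in competition with halogenation and 1,3-elimination, together with some loss of Z selectivity. The fallback puts the acyl group on after the contraction. It sets out from 22: the same one-pot bromination and extrusion is run with excess KOH/Al2O3 and the crude product is treated with K2CO3 in MeOH, which should give the 8-hydroxy (4Z)-cyclodecene tris-silyl ether F1. Acylation of its only free secondary hydroxyl with (E)-2-methylbut-2-enoyl chloride, Et3N and DMAP in CH2Cl2 returns the route at 25.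

Step 15 (transfer hydrogenation). The process at risk is poor facial selectivity when the catalyst meets the conformational bias of the eleven-membered ring, or slow C4 epimerisation if the ketone is held as a hemiketal. The fallback sets C3 after the ring contraction, on the enone. It sets out from 20: NaBH4 in MeOH at −20 °C gives the 3-hydroxy-4-methyl sulfone as a C3/C4 mixture F2. The conditions of step 17, with the hydroxyl carried as its alkoxide, give the (4Z)-cyclodecen-3-ol epimeric at C3 F3. MnO2 in CH2Cl2 oxidises this only free allylic hydroxyl to the (4Z)-cyclodec-4-en-3-one F4. Corey–Bakshi–Shibata reduction with the (R)-methyl oxazaborolidine and catecholborane (toluene, −78 °C, alkenyl branch as the large group) should give the (3S)-allylic alcohol F5. The desilylation of step 18 applied to F5 returns the route at 26.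

Step 11 (hydride shift with the enal). The process at risk is slow hemiacetal formation and hydride transfer from the conjugated, α-branched aldehyde, with 1,3-acyl migration or reductive C–S cleavage by residual Sm(II) as competing paths. The fallback runs the hydride shift with a more electrophilic aldehyde and exchanges the ester afterwards. It sets out from 16: 4-nitrobenzaldehyde with the same samarium catalyst gives the anti 6-hydroxy 8-(4-nitrobenzoate) thiacycle F6. TBSCl, imidazole and DMF give its 6-O-TBS ether F7. K2CO3 in MeOH removes the benzoate to give the 6-O-TBS 8-hydroxy thiacycle F8. (E)-2-Methylbut-2-enoyl chloride, Et3N and DMAP return the route at 18.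

**Further compounds**

F1 | step 17 | 8-hydroxy (4Z)-cyclodecene tris-silyl ether (25 without the tigloyl group) | CC(C)(C)[Si](C)(C)O[C@@H]1/C=C(/C)[C@@H](O[Si](C)(C)C(C)(C)C)CC[C@](C)(O)C[C@@H](O)[C@@H]1C(=C)CO[Si](C)(C)C(C)(C)C
F2 | step 15 | 3-hydroxy-4-methyl sulfone, C3/C4 mixture | CC(C)(C)[Si](C)(C)O[C@@H]1CS(=O)(=O)C(C)C(O)CC[C@](C)(O)C[C@@H](OC(=O)/C(C)=C/C)[C@@H]1C(=C)CO[Si](C)(C)C(C)(C)C
F3 | step 15 | (4Z)-cyclodecen-3-ol epimeric at C3 (6,12-bis-O-TBS, 8-O-tigloyl) | CC(C)(C)[Si](C)(C)O[C@@H]1/C=C(/C)C(O)CC[C@](C)(O)C[C@@H](OC(=O)/C(C)=C/C)[C@@H]1C(=C)CO[Si](C)(C)C(C)(C)C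
F4 | step 15 | (4Z)-cyclodec-4-en-3-one | CC(C)(C)[Si](C)(C)O[C@@H]1/C=C(/C)C(=O)CC[C@](C)(O)C[C@@H](OC(=O)/C(C)=C/C)[C@@H]1C(=C)CO[Si](C)(C)C(C)(C)C
F5 | step 15 | (3S)-allylic alcohol (25 without the 3-silyl group) | CC(C)(C)[Si](C)(C)O[C@@H]1/C=C(/C)[C@@H](O)CC[C@](C)(O)C[C@@H](OC(=O)/C(C)=C/C)[C@@H]1C(=C)CO[Si](C)(C)C(C)(C)C
F6 | step 11 | anti 6-hydroxy 8-(4-nitrobenzoate) thiacycle | O[C@@H]1CSCC(=O)CC[C@](C)(O)C[C@@H](OC(=O)c2ccc(cc2)[N+](=O)[O-])[C@@H]1C(=C)CO[Si](C)(C)C(C)(C)C
F7 | step 11 | 6-O-TBS ether of F6 | CC(C)(C)[Si](C)(C)O[C@@H]1CSCC(=O)CC[C@](C)(O)C[C@@H](OC(=O)c2ccc(cc2)[N+](=O)[O-])[C@@H]1C(=C)CO[Si](C)(C)C(C)(C)C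
F8 | step 11 | 6-O-TBS 8-hydroxy thiacycle | CC(C)(C)[Si](C)(C)O[C@@H]1CSCC(=O)CC[C@](C)(O)C[C@@H](O)[C@@H]1C(=C)CO[Si](C)(C)C(C)(C)C
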